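## Structural features

Compound 32 is an achiral trimeric acylphloroglucinol. Three hexasubstituted benzene rings, each with a butyryl group, are joined in a row by two CH2 bridges (ring A–CH2–ring B–CH2–ring C). Ring B is a 2,4,6-trihydroxybutyrophenone that carries the bridges on C3 and C5. Rings A and C are constitutional isomers: in ring A the O-methyl lies between the C-methyl and the butyryl group (para to the bridge), in ring C it lies between the C-methyl and the bridge (para to the butyryl group). There is no stereocentre, so the problem is purely regiochemical: nine oxygens, two of them methylated at non-equivalent sites, and three acyl groups on three rings. The free polyphenol is the fragile part: it oxidises in air, and its bis(hydroxyaryl)methane bridges are cleaved and scrambled by acid or base, so the phenols must be unveiled last under neutral conditions and the ketones kept away from organolithium and amide bases. The key step uses ring C: C4–C5–C6–C1 correspond to the ester carbon, C2, C3 and C4 of a 3-methoxy-2-methylpent-2-enoate, which already holds the C6 O-methyl, the C5 methyl and the bridge carbon. C2–C3 are the alkyne carbons of a 1-bromo ynone, which brings the butyryl group and a bromine that marks the C2 oxygen.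

## Logic of the disconnections

32 is cut at five benzyl O–C bonds to give 31. The free nonaphenol cannot be carried through any bond-forming step, and hydrogenolysis is a neutral last step. The demand is that three aryl ketones and two methyl ethers survive it.

31 is cut at the C2–O bond of ring C to give bromide 30. This oxygen, between bridge and butyryl, is the one that neither cycloaddition partner can supply directly, and a bromine on the alkyne marks its place. The forward step must substitute a doubly ortho-substituted aryl bromide; the ortho carbonyl assists it.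

30 is cut at the two aryl–acyl bonds on rings A and B to give 29. The ketones would not survive the organolithium and amide-base steps that precede 29, and each ring has only one free position, so the regiochemistry is automatic. The forward acylation must avoid acid damage to benzyl ethers and bridges.

29 is cut at the C1–C2 and C3–C4 bonds of ring C to give diene 24 and ynone 27. This is the point of greatest simplification: a hexasubstituted ring with five different substituents comes from an acyclic ester and a six-carbon alkyne, with each substituent fixed by its position in a chain. The forward step must pair the diene terminus with the bromine-bearing carbon and must close the ring before bromide is lost.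

24 is cut at the O–Si bond to give 22, and 22 at its enol O–CH3 bond to give 20. The enol ether oxygen becomes the C6 O-methyl of ring C, so this methylation is regiospecific by construction. The forward steps need γ-deprotonation and a geometry at C3=C4 that allows the s-cis diene.

20 is cut at the CH2–CH2 bond between the future ring C C1 and the bridge carbon to give benzylic alcohol 15 and keto ester 16. The bridge carbon is thus attached to ring B from the start, and ring C is built onto it. The forward step needs a 2,4,6-trialkoxybenzyl electrophile, which must be made and consumed without isolation.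

15 is cut at its ring B–CH2OH bond to give bromide 12; 12 at the carbinol C–O bond to give 11; and 11 at the bond between ring B and the ring A aldehyde carbon to give 9 and 5. Two bromines on ring B define both attachment points, so neither has to be chosen by electrophilic substitution between rings of similar reactivity. The forward steps need mono-exchange of a dibromide and an ionic reduction that spares benzyl ethers.

5 is cut back through 4 and 3 to 1 (two benzyl O–C bonds, one methyl O–C bond, one aryl–CHO bond). The symmetry of 1 makes formylation unambiguous, and the aldehyde then distinguishes the para hydroxyl for methylation. 9 is cut back through 8 and 7 to 6 (two C–Br and three benzyl O–C bonds). 27 is cut back through 26 to 25 (the C–Br bond and the oxidation level).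

## Other disconnections considered

Alternative 1: Ring A is cut at C6–C1 and C2–C3. In the forward sense 3-methoxy-2-methylcyclobut-2-enone A1 is heated with siloxyalkyne A2, which carries the ring B–ring C diarylmethane. The cyclobutenone opens to a vinylketene, adds to the ynol ether, and the ring closes by 6π electrocyclisation to phenol A3.
- In its favour: the three oxygens of ring A arrive fully differentiated (free OH, silyl ether, methyl ether), and the conditions are thermal and neutral. The regiochemistry follows from ketene and ynol ether polarity and is more predictable than that of the chosen cycloaddition; on this point it is the better plan. The free C6 hydroxyl next to C5–H could also direct the later butyrylation of ring A.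
- Against it: ring A is the ring that classical chemistry already handles well (three steps from 1 by symmetry and chelation). A1 has to be made, and A2 needs a long sequence in which ring C is built classically and an arylacetic ester is homologated to the ynol ether. None of the three butyryl groups is delivered, so three acylations follow instead of two.
- Comparison: equal on stereochemistry (none) and on the neutral finish; longer overall.

Alternative 2: Ring C is cut at C4–C5 and C6–C1. Cyclobutenone A4, with the ring A–ring B arylmethyl group on C2 and a benzyloxy group on C3, is heated with 1-methoxyprop-1-yne A5 to give phenol A6.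
- In its favour: it builds the same ring as the chosen plan, and all three ring C oxygens are in place after the key step. No halogen-to-oxygen exchange is needed, which is a real advantage over the chosen plan, and the regiochemistry is again reliable.
- Against it: the ring C butyryl group is not delivered and must go onto C3–H between OH and OBn, so three hindered acylations are needed. A4 would come from ketene chemistry on the valuable ring A–ring B fragment, and A5 is volatile and has to be prepared.
- Comparison: step count about equal (one step saved after the key step, one more ring to acylate). The cascade needs prolonged heating, whereas the chosen cycloaddition should run near room temperature.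

Alternative 3: Ring B is cut at C3–C4 and C6–C1. Bis-silyloxy diene A7, carrying the ring A arylmethyl group, is condensed with malonyl dichloride A8, carrying the ring C arylmethyl group, under a silyl triflate to give benzoate A9.
- In its favour: it is the most convergent plan, joining two outer fragments of similar size while making the central ring; on convergence it is better than the chosen plan. Ring B's hydroxyls appear free and distinct from the outer-ring ethers.
- Against it: malonyl dichlorides can close through oxygen to 4-hydroxy-2-pyranones, and a monosubstituted one such as A8 can lose HCl to a chlorocarbonyl ketene. The Lewis acid and the HCl meet two acid-labile 2,4,6-trialkoxybenzyl groups. A9 has CO2Me where butyryl is needed, and converting an ester flanked by two hydroxyls into a propyl ketone costs several steps. Rings A and C also still need their acyl groups.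
- Comparison: mechanistically less secure than either cycloaddition and longer after the key step.

Key step: step 15

Remarks on the chemistry:
- Mapping diene and ynone onto ring C (ester carbon → C4, C2 → C5, C3 → C6, C4 → C1, bromine-bearing alkyne carbon → C2, acyl-bearing alkyne carbon → C3) reproduces 29 and then 32 atom for atom, so the connectivities of 24, 27 and 29 need no correction.
- The arylmethyl group of 24 is specified trans to C2 (3Z), the only geometry that can reach the s-cis conformation. 22 is carried as an E/Z mixture and 24 as a mixture at its ketene acetal double bond, since both vanish in 29.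
- Lithium alkoxides formed by simple deprotonation of a numbered alcohol are not numbered separately.
- Ar = 2,4,6-tris(benzyloxy)-3-[2,6-bis(benzyloxy)-4-methoxy-3-methylbenzyl]phenyl.

## Steps

Step 1
Reactants: 1 2-methylbenzene-1,3,5-triol
Product: 3 2,4,6-trihydroxy-3-methylbenzaldehyde, via iminium chloride 2 (not isolated)
Conditions: POCl3, DMF, EtOAc, 0 °C → rt; then H2O, 60 °C
Reagents that add atoms: N,N-dimethylformamide CN(C)C=O; water O
Why: Vilsmeier–Haack formylation; the two free ring positions of 1 are equivalent, so one aldehyde forms, and the iminium group of 2 deactivates the ring against a second formylation before hydrolysis gives 3.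

Step 2
Reactants: 3 2,4,6-trihydroxy-3-methylbenzaldehyde
Product: 4 2,6-dihydroxy-4-methoxy-3-methylbenzaldehyde
Conditions: Me2SO4 (1.05 equiv), K2CO3 (1.1 equiv), acetone, 0 °C → rt
Reagents that add atoms: dimethyl sulfate COS(=O)(=O)OC
Why: Williamson O-methylation; the hydroxyl para to the formyl group is the most acidic and cannot chelate to the carbonyl, so one equivalent of methylating agent with a weak base should take it preferentially, placing the O-methyl next to the C-methyl and para to the future bridge carbon.

Step 3
Reactants: 4 2,6-dihydroxy-4-methoxy-3-methylbenzaldehyde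
Product: 5 2,6-bis(benzyloxy)-4-methoxy-3-methylbenzaldehyde
Conditions: BnBr, K2CO3, DMF, 60 °C
Reagents that add atoms: benzyl bromide BrCc1ccccc1
Why: Williamson etherification under more forcing conditions benzylates both chelated hydroxyls; the formyl group keeps the ring carbon poorly nucleophilic, so C-benzylation is not expected.

Step 4
Reactants: 6 benzene-1,3,5-triol
Product: 7 benzene-1,3,5-triyl triacetate
Conditions: Ac2O, pyridine, rt
Reagents that add atoms: acetic anhydride CC(=O)OC(C)=O
Why: Exhaustive O-acetylation; the acetates mask the phenols so that step 5 never exposes the polyphenoxide of 6, which benzylates on carbon.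

Step 5
Reactants: 7 benzene-1,3,5-triyl triacetate
Product: 8 1,3,5-tris(benzyloxy)benzene
Conditions: BnCl, NaH, DMF, 0 °C; H2O (slow addition), 0 °C → rt
Reagents that add atoms: benzyl chloride ClCc1ccccc1
Why: In situ deacetylation–Williamson benzylation; NaOH formed slowly from NaH and water cleaves one acetate at a time and each phenoxide is benzylated at once, so O-alkylation should prevail.

Step 6
Reactants: 8 1,3,5-tris(benzyloxy)benzene
Product: 9 1,3,5-tris(benzyloxy)-2,4-dibromobenzene
Conditions: NBS (2.05 equiv), CH2Cl2, 0 °C → rt
Reagents that add atoms: N-bromosuccinimide O=C1CCC(=O)N1Br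
Why: Electrophilic aromatic bromination; the three ring positions are equivalent and each bromine lowers the reactivity, so two equivalents should stop at the dibromide, whose bromines become the two anchor points of ring B.

Step 7
Reactants: 9 1,3,5-tris(benzyloxy)-2,4-dibromobenzene; 5 2,6-bis(benzyloxy)-4-methoxy-3-methylbenzaldehyde
Product: 11 [2,6-bis(benzyloxy)-4-methoxy-3-methylphenyl][2,4,6-tris(benzyloxy)-3-bromophenyl]methanol (racemic), via aryllithium 10 (not isolated)
Conditions: n-BuLi (1.0 equiv), THF, –78 °C; then 5, –78 → –40 °C; H2O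
Reagents that add atoms: none
Why: Bromine–lithium exchange followed by 1,2-addition to the aldehyde; one equivalent exchanges one bromine only because 10 resists a second exchange, and at –78 °C the ortho benzyl ethers are not attacked; the carbinol stereocentre is racemic and is removed in step 8.

Step 8
Reactants: 11 [2,6-bis(benzyloxy)-4-methoxy-3-methylphenyl][2,4,6-tris(benzyloxy)-3-bromophenyl]methanol
Product: 12 1,3,5-tris(benzyloxy)-2-bromo-4-[2,6-bis(benzyloxy)-4-methoxy-3-methylbenzyl]benzene
Conditions: Et3SiH, CF3CO2H, CH2Cl2, –20 → 0 °C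
Reagents that add atoms: none
Why: Ionic hydrogenation; the carbinol flanked by four ortho alkoxy groups ionises in cold acid to a strongly stabilised diarylmethyl cation, which the silane reduces while aryl bromide and benzyl ethers stay intact.

Step 9
Reactants: 12 1,3,5-tris(benzyloxy)-2-bromo-4-[2,6-bis(benzyloxy)-4-methoxy-3-methylbenzyl]benzene
Product: 15 {2,4,6-tris(benzyloxy)-3-[2,6-bis(benzyloxy)-4-methoxy-3-methylbenzyl]phenyl}methanol (ArCH2OH), via aryllithium 13 (not isolated), via aldehyde 14 (not isolated)
Conditions: n-BuLi, THF, –78 °C; DMF, –78 → 0 °C; then MeOH, NaBH4, 0 °C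
Reagents that add atoms: N,N-dimethylformamide CN(C)C=O
Why: Second bromine–lithium exchange, formylation with DMF and borohydride reduction in one flask; the bromine fixes the site on ring B, which an electrophilic formylation could not distinguish from the free position of ring A.

Step 10
Reactants: 15 {2,4,6-tris(benzyloxy)-3-[2,6-bis(benzyloxy)-4-methoxy-3-methylbenzyl]phenyl}methanol; 16 methyl 2-methyl-3-oxobutanoate
Product: 20 methyl 5-Ar-2-methyl-3-oxopentanoate (racemic at C2), via benzylic mesylate 17 (not isolated), via benzylic chloride 18 (not isolated), via keto ester dianion 19 (not isolated)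
Conditions: 15: n-BuLi (1.0 equiv), THF, –78 °C; MsCl, –78 → –30 °C; added to 19 [from 16, LiN(i-Pr)2 (2.1 equiv), THF, 0 °C] at –78 → 0 °C; 1 M HCl
Reagents that add atoms: none
Why: γ-Alkylation of a β-keto ester dianion; the lithium alkoxide of 15 is mesylated and the lithium chloride formed converts 17 into 18, which is never concentrated and should be attacked at once by the terminal carbanion of 19; the C2 stereocentre of 20 disappears in step 11.

Step 11
Reactants: 20 methyl 5-Ar-2-methyl-3-oxopentanoate
Product: 22 methyl 5-Ar-3-methoxy-2-methylpent-2-enoate (E/Z mixture), via dimethyl ketal 21 (not isolated)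
Conditions: HC(OMe)3, MeOH, H2SO4 (cat.), rt → 50 °C
Reagents that add atoms: trimethyl orthoformate COC(OC)OC
Why: Acid-catalysed ketalisation with the orthoester and loss of methanol towards the ester should give the conjugated push–pull enol ether as the thermodynamic product; its oxygen becomes the C6 O-methyl of ring C.

Step 12
Reactants: 22 methyl 5-Ar-3-methoxy-2-methylpent-2-enoate
Product: 24 (3Z)-5-Ar-1,3-dimethoxy-2-methyl-1-(trimethylsilyloxy)penta-1,3-diene, via lithium dienolate 23 (not isolated)
Conditions: LiN(i-Pr)2, THF, –78 °C; Me3SiCl, –78 → 0 °C; pentane, filtration under Ar; used crude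
Reagents that add atoms: chlorotrimethylsilane C[Si](C)(C)Cl
Why: γ-Deprotonation of the vinylogous ester and O-silylation of the dienolate, the standard route to 1,3-dialkoxy-1-silyloxybutadienes; allylic strain with the C2 substituents should place the arylmethyl group trans to C2 (3Z).

Step 13
Reactants: 25 hex-1-yn-3-ol (racemic)
Product: 26 1-bromohex-1-yn-3-ol (racemic)
Conditions: NBS, AgNO3 (cat.), acetone, rt
Reagents that add atoms: N-bromosuccinimide O=C1CCC(=O)N1Br
Why: Silver-catalysed bromination of a terminal alkyne through the silver acetylide; the free alcohol is tolerated.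

Step 14
Reactants: 26 1-bromohex-1-yn-3-ol
Product: 27 1-bromohex-1-yn-3-one
Conditions: Dess–Martin periodinane, CH2Cl2, 0 °C → rt; used at once
Reagents that add atoms: none
Why: Dess–Martin oxidation of a secondary propargylic alcohol under neutral conditions that leave the bromoalkyne intact.

Step 15
Reactants: 24 (3Z)-5-Ar-1,3-dimethoxy-2-methyl-1-(trimethylsilyloxy)penta-1,3-diene; 27 1-bromohex-1-yn-3-one
Product: 29 1-[3-(Ar-methyl)-2-bromo-6-hydroxy-4-methoxy-5-methylphenyl]butan-1-one, via cycloadduct 28 (not isolated)
Conditions: toluene, –20 °C → rt; then 1 M HCl, THF, rt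
Reagents that add atoms: none
Why: Diene 24 has its largest HOMO coefficient at C4 and ynone 27 its largest LUMO coefficient at the bromine-bearing β-carbon, so they should combine in a concerted, strongly asynchronous Diels–Alder reaction in which the C4–Cβ bond (ring C C1–C2) leads and the bond from the ketene acetal carbon to Cα (ring C C3–C4) follows. The closest known reaction type is the cycloaddition of 1,3-dialkoxy-1-silyloxybutadienes to acetylenic ketones and esters, 3-halopropiolates included, followed by aromatisation. Ring C closes as a six-membered carbocycle by suprafacial [4πs+2πs] union of the two components, giving cyclohexa-1,4-diene 28. On acidic work-up the silyl methyl ketal of 28 loses methanol and the silyl group to a dienone, which tautomerises to phenol 29, hydrogen-bonded to the butyryl carbonyl. The two sp3 centres of 28 are transient and vanish on aromatisation, so no stereocentre needs control. The step needs regioselectivity, which the carbonyl polarisation of the ynone secures and a β-bromine is not expected to reverse, and it needs ring closure to outrun conjugate addition–elimination and attack at bromine. A non-polar solvent, the absence of a Lewis acid, the 3Z geometry and the 2,3-disubstitution that holds the diene s-cis all favour the cycloaddition. The result places the butyryl group para to the O-methyl and the bromine between bridge and butyryl.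

Step 16
Reactants: 29 1-[3-(Ar-methyl)-2-bromo-6-hydroxy-4-methoxy-5-methylphenyl]butan-1-one
Product: 30 the bis-butyryl bromide: 29 with butanoyl groups on the free position of ring A (C5) and of ring B (C1)
Conditions: n-PrCO2H, (CF3CO)2O, CH2Cl2, 0 °C → rt
Reagents that add atoms: butanoic acid CCCC(=O)O
Why: Friedel–Crafts acylation by the mixed anhydride; each target position is the only free site of an electron-rich trialkoxyarene and ring C is fully substituted, so regiochemistry is fixed, and trifluoroacetic acid is the only acid present; any ester formed at the ring C phenol is cleaved in step 17.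

Step 17
Reactants: 30 the bis-butyryl bromide
Product: 31 the pentabenzyl ether of 32: 30 with OH in place of Br at C2 of ring C
Conditions: Cu2O (cat.), 4,7-dihydroxy-1,10-phenanthroline (cat.), KOH, DMSO–H2O, 100 °C, N2
Reagents that add atoms: potassium hydroxide [K+].[OH-]
Why: Copper-catalysed Ullmann-type hydroxylation of an aryl bromide; the ortho carbonyl can chelate copper and assist insertion into the hindered C–Br bond, and benzyl ethers and aryl ketones should withstand aqueous hydroxide under nitrogen.

Step 18
Reactants: 31 the pentabenzyl ether of 32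
Product: 32 1-[3-[(3-butanoyl-2,6-dihydroxy-4-methoxy-5-methylphenyl)methyl]-5-[(3-butanoyl-2,4-dihydroxy-6-methoxy-5-methylphenyl)methyl]-2,4,6-trihydroxyphenyl]butan-1-one
Conditions: H2 (1 atm), Pd/C, EtOAc–MeOH, rt
Reagents that add atoms: none
Why: Hydrogenolysis of five aryl benzyl ethers under neutral conditions; the ketones, hydrogen-bonded to ortho hydroxyls once unveiled, and the methyl ethers should be untouched at one atmosphere, and the neutral finish avoids scrambling of the bridges.

## Compound list

1 | 2-methylbenzene-1,3,5-triol | Cc1c(O)cc(O)cc1O | starting material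
2 | N-methyl-N-[(2,4,6-trihydroxy-3-methylphenyl)methylidene]methanaminium chloride (not isolated) | C[N+](C)=Cc1c(O)c(C)c(O)cc1O.[Cl-] | intermediate
3 | 2,4,6-trihydroxy-3-methylbenzaldehyde | O=Cc1c(O)c(C)c(O)cc1O | intermediate
4 | 2,6-dihydroxy-4-methoxy-3-methylbenzaldehyde | O=Cc1c(O)c(C)c(OC)cc1O | intermediate
5 | 2,6-bis(benzyloxy)-4-methoxy-3-methylbenzaldehyde | O=Cc1c(OCc2ccccc2)c(C)c(OC)cc1OCc1ccccc1 | intermediate
6 | benzene-1,3,5-triol | Oc1cc(O)cc(O)c1 | starting material
7 | benzene-1,3,5-triyl triacetate | CC(=O)Oc1cc(OC(C)=O)cc(OC(C)=O)c1 | intermediate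
8 | 1,3,5-tris(benzyloxy)benzene | c1ccc(COc2cc(OCc3ccccc3)cc(OCc3ccccc3)c2)cc1 | intermediate
9 | 1,3,5-tris(benzyloxy)-2,4-dibromobenzene | Brc1c(OCc2ccccc2)cc(OCc2ccccc2)c(Br)c1OCc1ccccc1 | intermediate
10 | [2,4,6-tris(benzyloxy)-3-bromophenyl]lithium (not isolated) | [Li]c1c(OCc2ccccc2)cc(OCc2ccccc2)c(Br)c1OCc1ccccc1 | intermediate
11 | [2,6-bis(benzyloxy)-4-methoxy-3-methylphenyl][2,4,6-tris(benzyloxy)-3-bromophenyl]methanol, racemic | OC(c1c(OCc2ccccc2)c(C)c(OC)cc1OCc1ccccc1)c1c(OCc2ccccc2)cc(OCc2ccccc2)c(Br)c1OCc1ccccc1 | intermediate
12 | 1,3,5-tris(benzyloxy)-2-bromo-4-[2,6-bis(benzyloxy)-4-methoxy-3-methylbenzyl]benzene | Brc1c(OCc2ccccc2)cc(OCc2ccccc2)c(Cc2c(OCc3ccccc3)c(C)c(OC)cc2OCc2ccccc2)c1OCc1ccccc1 | intermediate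
13 | {2,4,6-tris(benzyloxy)-3-[2,6-bis(benzyloxy)-4-methoxy-3-methylbenzyl]phenyl}lithium (not isolated) | [Li]c1c(OCc2ccccc2)cc(OCc2ccccc2)c(Cc2c(OCc3ccccc3)c(C)c(OC)cc2OCc2ccccc2)c1OCc1ccccc1 | intermediate
14 | 2,4,6-tris(benzyloxy)-3-[2,6-bis(benzyloxy)-4-methoxy-3-methylbenzyl]benzaldehyde (not isolated) | O=Cc1c(OCc2ccccc2)cc(OCc2ccccc2)c(Cc2c(OCc3ccccc3)c(C)c(OC)cc2OCc2ccccc2)c1OCc1ccccc1 | intermediate
15 | {2,4,6-tris(benzyloxy)-3-[2,6-bis(benzyloxy)-4-methoxy-3-methylbenzyl]phenyl}methanol | OCc1c(OCc2ccccc2)cc(OCc2ccccc2)c(Cc2c(OCc3ccccc3)c(C)c(OC)cc2OCc2ccccc2)c1OCc1ccccc1 | intermediate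
16 | methyl 2-methyl-3-oxobutanoate | COC(=O)C(C)C(C)=O | starting material
17 | {2,4,6-tris(benzyloxy)-3-[2,6-bis(benzyloxy)-4-methoxy-3-methylbenzyl]phenyl}methyl methanesulfonate (not isolated) | CS(=O)(=O)OCc1c(OCc2ccccc2)cc(OCc2ccccc2)c(Cc2c(OCc3ccccc3)c(C)c(OC)cc2OCc2ccccc2)c1OCc1ccccc1 | intermediate
18 | 1,3,5-tris(benzyloxy)-2-(chloromethyl)-4-[2,6-bis(benzyloxy)-4-methoxy-3-methylbenzyl]benzene (not isolated) | ClCc1c(OCc2ccccc2)cc(OCc2ccccc2)c(Cc2c(OCc3ccccc3)c(C)c(OC)cc2OCc2ccccc2)c1OCc1ccccc1 | intermediate
19 | dilithium dianion of methyl 2-methyl-3-oxobutanoate (not isolated) | [Li+].[Li+].[CH2-]C(=O)[C-](C)C(=O)OC | intermediate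
20 | methyl 5-Ar-2-methyl-3-oxopentanoate, racemic at C2 | COC(=O)C(C)C(=O)CCc1c(OCc2ccccc2)cc(OCc2ccccc2)c(Cc2c(OCc3ccccc3)c(C)c(OC)cc2OCc2ccccc2)c1OCc1ccccc1 | intermediate
21 | methyl 5-Ar-3,3-dimethoxy-2-methylpentanoate (not isolated) | COC(=O)C(C)C(OC)(OC)CCc1c(OCc2ccccc2)cc(OCc2ccccc2)c(Cc2c(OCc3ccccc3)c(C)c(OC)cc2OCc2ccccc2)c1OCc1ccccc1 | intermediate
22 | methyl 5-Ar-3-methoxy-2-methylpent-2-enoate, E/Z mixture | COC(=O)C(C)=C(OC)CCc1c(OCc2ccccc2)cc(OCc2ccccc2)c(Cc2c(OCc3ccccc3)c(C)c(OC)cc2OCc2ccccc2)c1OCc1ccccc1 | intermediate
23 | lithium (3Z)-dienolate of 22 (not isolated) | [Li+].COC([O-])=C(C)/C(OC)=C/Cc1c(OCc2ccccc2)cc(OCc2ccccc2)c(Cc2c(OCc3ccccc3)c(C)c(OC)cc2OCc2ccccc2)c1OCc1ccccc1 | intermediate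
24 | (3Z)-5-Ar-1,3-dimethoxy-2-methyl-1-(trimethylsilyloxy)penta-1,3-diene | COC(O[Si](C)(C)C)=C(C)/C(OC)=C/Cc1c(OCc2ccccc2)cc(OCc2ccccc2)c(Cc2c(OCc3ccccc3)c(C)c(OC)cc2OCc2ccccc2)c1OCc1ccccc1 | intermediate
25 | hex-1-yn-3-ol, racemic | CCCC(O)C#C | starting material
26 | 1-bromohex-1-yn-3-ol, racemic | CCCC(O)C#CBr | intermediate
27 | 1-bromohex-1-yn-3-one | CCCC(=O)C#CBr | intermediate
28 | 1-[3-(Ar-methyl)-2-bromo-4,6-dimethoxy-5-methyl-6-(trimethylsilyloxy)cyclohexa-1,4-dien-1-yl]butan-1-one, diastereomer mixture (not isolated) | CCCC(=O)C1=C(Br)C(Cc2c(OCc3ccccc3)cc(OCc3ccccc3)c(Cc3c(OCc4ccccc4)c(C)c(OC)cc3OCc3ccccc3)c2OCc2ccccc2)C(OC)=C(C)C1(OC)O[Si](C)(C)C | intermediate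
29 | 1-[3-(Ar-methyl)-2-bromo-6-hydroxy-4-methoxy-5-methylphenyl]butan-1-one | CCCC(=O)c1c(Br)c(Cc2c(OCc3ccccc3)cc(OCc3ccccc3)c(Cc3c(OCc4ccccc4)c(C)c(OC)cc3OCc3ccccc3)c2OCc2ccccc2)c(OC)c(C)c1O | intermediate
30 | 29 with butanoyl on ring A C5 and ring B C1 (bis-butyryl bromide) | CCCC(=O)c1c(Br)c(Cc2c(OCc3ccccc3)c(C(=O)CCC)c(OCc3ccccc3)c(Cc3c(OCc4ccccc4)c(C)c(OC)c(C(=O)CCC)c3OCc3ccccc3)c2OCc2ccccc2)c(OC)c(C)c1O | intermediate
31 | pentabenzyl ether of 32 (30 with OH in place of Br) | CCCC(=O)c1c(O)c(Cc2c(OCc3ccccc3)c(C(=O)CCC)c(OCc3ccccc3)c(Cc3c(OCc4ccccc4)c(C)c(OC)c(C(=O)CCC)c3OCc3ccccc3)c2OCc2ccccc2)c(OC)c(C)c1O | intermediate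
32 | 1-[3-[(3-butanoyl-2,6-dihydroxy-4-methoxy-5-methylphenyl)methyl]-5-[(3-butanoyl-2,4-dihydroxy-6-methoxy-5-methylphenyl)methyl]-2,4,6-trihydroxyphenyl]butan-1-one | CCCC(=O)c1c(O)c(Cc2c(O)c(C)c(OC)c(C(=O)CCC)c2O)c(O)c(Cc2c(O)c(C(=O)CCC)c(O)c(C)c2OC)c1O | target

## Step count and least certain steps

Total: 18 steps. Longest linear sequence: 13 steps (steps 1, 2, 3, 7, 8, 9, 10, 11, 12, 15, 16, 17, 18; the branch from 6 through steps 4–6 is equally long).

Step 15 (key step). Three processes may compete with the cycloaddition: transfer of bromine from the bromoalkyne to the nucleophilic diene terminus, conjugate addition followed by loss of bromide instead of ring closure, and hydrolysis of the silyl ketene acetal if the addition is slowed by the bulky arylmethyl group. Aromatisation with loss of silanol instead of methanol would leave a C4 methyl ether. The fallback gives up the de novo ring and forms the ring B–ring C bridge in the classical way. It sets out from 15, with the ring C ketone made from 1. Friedel–Crafts butyrylation of 1 (butanoyl chloride, AlCl3) would give 1-(2,4,6-trihydroxy-3-methylphenyl)butan-1-one F1. Methylation of the hydroxyl para to the carbonyl, as in step 2, would give 1-(2,6-dihydroxy-4-methoxy-3-methylphenyl)butan-1-one F2. Acid-catalysed Friedel–Crafts benzylation of F2 (used in excess) at its only free ring position with 15 (BF3·OEt2 cat., CH2Cl2, –20 °C) would give the ring C resorcinol F3. Bis-butyrylation of F3 under the conditions of step 16, followed by brief K2CO3 in MeOH to cleave any aryl ester, comes back to the route at 31.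

Step 10. The 2,4,6-trialkoxybenzyl chloride may ionise and alkylate the free ring positions of a second molecule before it meets the dianion, or proton transfer may quench the dianion. The fallback sets out from aldehyde 14, isolated by aqueous work-up of step 9 before any borohydride is added. Aldol addition of dianion 19 would give methyl 5-Ar-5-hydroxy-2-methyl-3-oxopentanoate F4. Ionic hydrogenation of its strongly activated benzylic hydroxyl (Et3SiH, CF3CO2H, CH2Cl2, –40 °C), as in step 8, comes back at 20.

Step 11. Loss of methanol from ketal 21 may stall, or the enol ether may hydrolyse back on work-up. The fallback sets out from 20. Enol sulfonylation (TsCl, N-methylimidazole, Et3N) would give methyl 5-Ar-2-methyl-3-(tosyloxy)pent-2-enoate F5, and addition–elimination with NaOMe in MeOH comes back at 22.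

Step 16. Acylation at the two positions flanked by alkoxy groups may be incomplete, and the liberated acid may cause debenzylation or retro-Friedel–Crafts cleavage of a bridge. The fallback sets out from 29. A double Vilsmeier–Haack formylation (POCl3, DMF), less demanding sterically and free of protic acid, would give the bis-formyl compound F6. n-PrMgCl at –78 °C should add to the two aldehydes, not to the hindered, phenoxide-deactivated ring C ketone, giving the bis(1-hydroxybutyl) compound F7. Dess–Martin oxidation comes back at 30.

Step 17. Insertion into the doubly ortho-substituted, electron-rich C–Br bond may be slow, so that reductive loss of bromine or base-mediated oxidation next to the ketones takes over. The fallback sets out from 30. Palladium-catalysed C–O coupling with benzyl alcohol (Pd2(dba)3, RockPhos, Cs2CO3, toluene, 90 °C) would give the C2 benzyl ether F8. Hydrogenolysis under the conditions of step 18 removes six benzyl groups and comes back at 32.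

## Further compounds

F1 | step 15 | 1-(2,4,6-trihydroxy-3-methylphenyl)butan-1-one | CCCC(=O)c1c(O)cc(O)c(C)c1O
F2 | step 15 | 1-(2,6-dihydroxy-4-methoxy-3-methylphenyl)butan-1-one | CCCC(=O)c1c(O)cc(OC)c(C)c1O
F3 | step 15 | 1-[3-(Ar-methyl)-2,6-dihydroxy-4-methoxy-5-methylphenyl]butan-1-one | CCCC(=O)c1c(O)c(Cc2c(OCc3ccccc3)cc(OCc3ccccc3)c(Cc3c(OCc4ccccc4)c(C)c(OC)cc3OCc3ccccc3)c2OCc2ccccc2)c(OC)c(C)c1O
F4 | step 10 | methyl 5-Ar-5-hydroxy-2-methyl-3-oxopentanoate, diastereomer mixture | COC(=O)C(C)C(=O)CC(O)c1c(OCc2ccccc2)cc(OCc2ccccc2)c(Cc2c(OCc3ccccc3)c(C)c(OC)cc2OCc2ccccc2)c1OCc1ccccc1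
F5 | step 11 | methyl 5-Ar-2-methyl-3-(tosyloxy)pent-2-enoate | COC(=O)C(C)=C(OS(=O)(=O)c1ccc(C)cc1)CCc1c(OCc2ccccc2)cc(OCc2ccccc2)c(Cc2c(OCc3ccccc3)c(C)c(OC)cc2OCc2ccccc2)c1OCc1ccccc1
F6 | step 16 | 29 with formyl groups on ring A C5 and ring B C1 | CCCC(=O)c1c(Br)c(Cc2c(OCc3ccccc3)c(C=O)c(OCc3ccccc3)c(Cc3c(OCc4ccccc4)c(C)c(OC)c(C=O)c3OCc3ccccc3)c2OCc2ccccc2)c(OC)c(C)c1O
F7 | step 16 | 29 with 1-hydroxybutyl groups on ring A C5 and ring B C1, diastereomer mixture | CCCC(=O)c1c(Br)c(Cc2c(OCc3ccccc3)c(C(O)CCC)c(OCc3ccccc3)c(Cc3c(OCc4ccccc4)c(C)c(OC)c(C(O)CCC)c3OCc3ccccc3)c2OCc2ccccc2)c(OC)c(C)c1O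
F8 | step 17 | 30 with benzyloxy in place of bromine at C2 of ring C | CCCC(=O)c1c(OCc2ccccc2)c(Cc2c(OCc3ccccc3)c(C(=O)CCC)c(OCc3ccccc3)c(Cc3c(OCc4ccccc4)c(C)c(OC)c(C(=O)CCC)c3OCc3ccccc3)c2OCc2ccccc2)c(OC)c(C)c1O
A1 | alternative 1 | 3-methoxy-2-methylcyclobut-2-en-1-one | COC1=C(C)C(=O)C1
A2 | alternative 1 | triisopropylsilyl ynol ether carrying the benzyl-protected ring B–ring C diarylmethane | CC(C)[Si](OC#CCc1c(OCc2ccccc2)cc(OCc2ccccc2)c(Cc2c(OCc3ccccc3)cc(OCc3ccccc3)c(C)c2OC)c1OCc1ccccc1)(C(C)C)C(C)C
A3 | alternative 1 | benzannulation product with ring A as C6 phenol, C2 silyl ether, C4 methyl ether | COc1cc(O)c(Cc2c(OCc3ccccc3)cc(OCc3ccccc3)c(Cc3c(OCc4ccccc4)cc(OCc4ccccc4)c(C)c3OC)c2OCc2ccccc2)c(O[Si](C(C)C)(C(C)C)C(C)C)c1C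
A4 | alternative 2 | 3-(benzyloxy)-2-(Ar-methyl)cyclobut-2-en-1-one | O=C1CC(OCc2ccccc2)=C1Cc1c(OCc2ccccc2)cc(OCc2ccccc2)c(Cc2c(OCc3ccccc3)c(C)c(OC)cc2OCc2ccccc2)c1OCc1ccccc1
A5 | alternative 2 | 1-methoxyprop-1-yne | COC#CC
A6 | alternative 2 | benzannulation product with ring C as C4 phenol, C2 benzyl ether, C6 methyl ether | COc1c(C)c(O)cc(OCc2ccccc2)c1Cc1c(OCc2ccccc2)cc(OCc2ccccc2)c(Cc2c(OCc3ccccc3)c(C)c(OC)cc2OCc2ccccc2)c1OCc1ccccc1
A7 | alternative 3 | 1-methoxy-1,3-bis(trimethylsilyloxy)penta-1,3-diene with the protected ring A aryl group on C5 | COC(O[Si](C)(C)C)=CC(O[Si](C)(C)C)=CCc1c(OCc2ccccc2)c(C)c(OC)cc1OCc1ccccc1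
A8 | alternative 3 | 2-[2,4-bis(benzyloxy)-6-methoxy-5-methylbenzyl]malonyl dichloride | O=C(Cl)C(Cc1c(OCc2ccccc2)cc(OCc2ccccc2)c(C)c1OC)C(=O)Cl
A9 | alternative 3 | methyl 2,4,6-trihydroxy-3,5-bis(arylmethyl)benzoate | COC(=O)c1c(O)c(Cc2c(OCc3ccccc3)c(C)c(OC)cc2OCc2ccccc2)c(O)c(Cc2c(OCc3ccccc3)cc(OCc3ccccc3)c(C)c2OC)c1O
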